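The partner charged stands to the starting material charged in amber as 40.0 %. This charge ratio, partner charged over starting material charged, is my ceiling on target wherever it lies below the whole charge: each partner gives one second intermediate, and each target takes one. Amber has less partner than starting material, so partner is its limiting reagent.

| flask | starting material | partner | remark | time |
|---|---|---|---|---|
| Tuesday's | 13 mM | 8 mM | run made earlier |  |
| Saturday's | 10 mM | 8 mM | run made earlier |  |
| amber | 20 mM | 8.00 mM |  | 20 h |
| violet | 20 mM | 25.0 mM |  | 20 h |
| red | 20 mM | 80.0 mM |  | 20 h |
| teal | 20 mM | 250 mM |  | 20 h |
| green | 20 mM | 800 mM |  | 20 h |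

| run | time / h | target / % | starting material / % |
|---|---|---|---|
| Tuesday's | 0.500 | 0.6 | 30.1 |
| Tuesday's | 1.33 | 2.5 | 4.4 |
| Tuesday's | 2.50 | 7.7 | 0 |
| Tuesday's | 4.00 | 15.5 | 0.1 |
| Saturday's | 0.500 | 0.3 | 30.6 |
| Saturday's | 1.33 | 2.3 | 3.8 |
| Saturday's | 2.50 | 7.4 | 0.6 |
| Saturday's | 4.00 | 15.9 | 0.5 |

(standard deviation of a reading: 0.3 percentage points)

- percent here means starting material units held: one idle adduct counts as two
- what is said of target includes idle adduct
- what was read earlier has a scatter of 0.3 percentage points, one standard deviation
- steps thought possible: partner -> second intermediate; open intermediate + second intermediate -> target; starting material -> open intermediate; starting material + second intermediate -> side product; starting material + target <-> idle adduct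
- in an amount of target, one idle adduct counts as one target
- "hardly changes" means that all values lie within two and a half points (for a concentration: within two and a half percent of the largest)

- amount of target at the end, in percent of the starting material charged for amber, violet, red, teal, green, in this order
- the shape of the row from first to last (hardly changes / falls all the way / rises, then falls / falls, then rises / rises all the way)

That ceiling is my first way to the number. The second comes from the readings. Tuesday's and Saturday's runs differ in starting material, 13 mM against 10 mM, but have the same partner, and at 4.00 h they read 15.5 % and 15.9 % of target. Starting material is down to 4.4 % by 1.33 h on Tuesday, so target forms from what waits as open intermediate. Target gained per hour, over what is not yet target, reads 0.0615 h⁻¹ on Tuesday and 0.0674 h⁻¹ on Saturday.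

Held for 20 h in amber, Tuesday's pace gives 70.8 %, so my two ways part. The pace is the one that cheats: it asks for 14.2 mM of target, more than the 8.00 mM of partner charged, and it keeps second intermediate level while each target removes one. I commit to just under 40.0 % for amber.

In violet the ratio is 125 %, so starting material becomes the limiting charge and the ceiling is the whole of it. The pace, scaled with the partner, gives 97.9 %. Nearness to that ceiling is no check: any large pace in this reckoning comes close to it, and this pace still keeps second intermediate level. So I commit to a figure below 97.9 % for violet, and these runs do not read what goes to side product.

The forecast gives 37 %, 90 %, 93 %, 83 % and 65 %, shape rises, then falls. Its violet is lower than my pace figure. Of the later points it says: “The fall at high partner is therefore a judgement, not a measurement.”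

The row reads 36.4 %, 86.0 %, 83.7 %, 67.5 % and 48.1 %, shape rises, then falls.

    partner → second intermediate (k = 1.14 × 10⁻⁴ s⁻¹)
    open intermediate + second intermediate → target (k = 0.00402 M⁻¹ s⁻¹)
    starting material → open intermediate (k = 6.43 × 10⁻⁴ s⁻¹)
    starting material + second intermediate → side product (k = 0.0151 M⁻¹ s⁻¹)
    starting material + target ⇌ idle adduct, settled at all times (K = 78.0 M⁻¹)

Amber ends at 36.4 % because of the shrinking supply of partner: the same run with that supply held reaches 97.1 %. At 200 h amber holds 37.8 % of target and 2.21 % of side product, together 40.0 %, which is its charge ratio. In violet the ratio of 125 % leaves a surplus of charged partner over starting material of 5.00 mM, and 5.00 mM of second intermediate stands there at 200 h.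

The earlier runs and the new flask stem from a simulated flask for an exercise, noise included.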